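The resorcinol ring is built last rather than carried through: a thermal pericyclic cascade joins a 3-alkylcyclobutenone and ethoxyacetylene. The feature exploited is the benzene ring with oxygen on C1 and C3, the side chain on C5 and hydrogen on C2, C4 and C6: C4, C5, C6 and C1 with its oxygen come from the cyclobutenone, C2 and C3 with its oxygen from the alkyne. One operation forms C1–C2 and C3–C4, re-forms C1–C6 and aromatises, with the 1,3,5-pattern fixed by alkyne polarisation. The precursor is (S)-heptadecan-3-yl benzoate carrying a 3-oxocyclobut-1-enyl group on chain carbon 17, made from 1-hexadecyne by ynone reduction and an alkyne walk.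

Key step: step 7

Remark: ring atoms are numbered as in the product phenol (C1 free OH, C3 ethoxy, C5 chain) and the chain as heptadecan-3-ol; the (S,S) catalyst antipode is assumed in step 2 because the carbinol keeps its S descriptor when the alkynyl branch becomes the saturated chain.

Step 1
Reactants: 1 1-hexadecyne; 2 N-methoxy-N-methylpropanamide
Product: 4 nonadec-4-yn-3-one, via lithium hexadec-1-yn-1-ide 3 (not isolated)
Conditions: n-BuLi, THF, −78 → 0 °C; then 2, −78 → 0 °C; 1 M HCl
Reagents that add atoms: N-methoxy-N-methylpropanamide (2), CCC(=O)N(C)OC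
Why: Weinreb ketone synthesis, in which the lithium acetylide adds once to the amide and the chelated tetrahedral adduct collapses to the ynone only on acidic quench, so over-addition should not occur.

Step 2
Reactants: 4 nonadec-4-yn-3-one
Product: 5 (S)-nonadec-4-yn-3-ol
Conditions: RuCl[(S,S)-TsDPEN](p-cymene) (2 mol %, activated with KOH), i-PrOH, rt
Reagents that add atoms: none
Why: Noyori asymmetric transfer hydrogenation of an alkynyl ketone, in which the alkyne takes the place of the aryl group of aryl ketones in the six-membered outer-sphere transition state, so the (S,S) catalyst should set the carbinol carbon as S.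

Step 3
Reactants: 5 (S)-nonadec-4-yn-3-ol
Product: 7 (S)-nonadec-18-yn-3-ol, via dipotassium alkoxide acetylide 6 (not isolated)
Conditions: KH, H2N(CH2)3NH2 (potassium 3-aminopropylamide formed in situ), 0 °C → rt; then H2O
Reagents that add atoms: none
Why: Alkyne zipper reaction, in which reversible propargyl–allenyl proton shifts move the triple bond away from the alkoxide-blocked carbinol carbon until the terminal acetylide is reached as the thermodynamic sink; the C–H next to the alkoxide is not removed, so the S configuration should be retained.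

Step 4
Reactants: 7 (S)-nonadec-18-yn-3-ol; 8 benzoyl chloride
Product: 9 (S)-nonadec-18-yn-3-yl benzoate
Conditions: BzCl, pyridine, DMAP (cat.), CH2Cl2, 0 °C → rt
Reagents that add atoms: benzoyl chloride (8), O=C(Cl)c1ccccc1
Why: DMAP-catalysed O-acylation, which leaves the C–O bond of the stereocentre intact; the benzoate should tolerate ZnCl2, Zn/AcOH, 80 °C and cold BBr3, keeps the alcohol away from acyl chlorides and ketenes, and adds a UV chromophore.

Step 5
Reactants: 9 (S)-nonadec-18-yn-3-yl benzoate; 10 trichloroacetyl chloride
Product: 11 (S)-17-(4,4-dichloro-3-oxocyclobut-1-en-1-yl)heptadecan-3-yl benzoate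
Conditions: Zn(Cu), Cl3CCOCl (slow addition), Et2O/DME, rt
Reagents that add atoms: trichloroacetyl chloride (10), ClC(Cl)(Cl)C(Cl)=O
Why: Ketene–alkyne [2+2] cycloaddition, in which dichloroketene released by zinc bonds through its carbonyl carbon to the terminal alkyne carbon and so should give the 3-alkyl-4,4-dichlorocyclobutenone regioisomer, while DME ties up ZnCl2.

Step 6
Reactants: 11 (S)-17-(4,4-dichloro-3-oxocyclobut-1-en-1-yl)heptadecan-3-yl benzoate
Product: 12 (S)-17-(3-oxocyclobut-1-en-1-yl)heptadecan-3-yl benzoate
Conditions: Zn dust, AcOH, TMEDA, EtOH, 0 °C → rt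
Reagents that add atoms: none
Why: Reductive dechlorination of an α,α-dichloroketone by zinc through the zinc enolate, which acetic acid protonates; the TMEDA-buffered medium should suppress migration of the ring double bond and the benzoate is inert.

Step 7
Reactants: 12 (S)-17-(3-oxocyclobut-1-en-1-yl)heptadecan-3-yl benzoate; 13 ethoxyacetylene
Product: 18 (S)-17-(3-ethoxy-5-hydroxyphenyl)heptadecan-3-yl benzoate, via vinylketene 14 (not isolated), via vinylcyclobutenone adduct 15 (not isolated), via dienylketene 16 (not isolated), via cyclohexadienone tautomer 17 (not isolated)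
Conditions: ethoxyacetylene (3 equiv, hexanes solution), PhMe, 80 °C, sealed tube
Reagents that add atoms: ethoxyacetylene (13), CCOC#C
Why: Heating should open cyclobutenone 12 by reversible conrotatory 4π cleavage of its C1–C6 bond (C1 carbonyl carbon, C4 ring CH, C5 chain-bearing carbon, C6 ring CH2) to vinylketene 14, which ethoxyacetylene captures in a [2+2] cycloaddition that forms C1–C2 and C3–C4 and gives vinylcyclobutenone 15. A second 4π opening of 15 (cleavage of C1–C4) gives dienylketene 16, and the only ring made in this step is closed by thermal disrotatory 6π electrocyclization forming C1–C6, after which cyclohexadienone 17 enolises to the phenol. The closest known reaction type is the Danheiser benzannulation of 3-alkylcyclobutenones with alkoxy- or siloxyalkynes, of which this is the least hindered case, and all atoms of both partners end up in the product. The selectivity required is the orientation of the ketene–alkyne [2+2], secured by the polarisation of the ynol ether: its nucleophilic CH carbon attacks the electrophilic ketene carbon C1, so OEt lands on C3, C2 stays unsubstituted and the chain sits meta to both oxygens. No stereocentre is formed, since the sp3 ring carbons of 15 and 17 disappear on aromatisation, and the benzoate-bearing carbinol carbon of the side chain is remote and inert; the excess of alkyne should keep the ketene from acylating the phenol as it forms.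

Step 8
Reactants: 18 (S)-17-(3-ethoxy-5-hydroxyphenyl)heptadecan-3-yl benzoate
Product: 19 (S)-17-(3,5-dihydroxyphenyl)heptadecan-3-yl benzoate
Conditions: BBr3 (4 equiv), CH2Cl2, −78 → 0 °C; then H2O
Reagents that add atoms: none
Why: Lewis-acid cleavage of an aryl alkyl ether, in which boron binds the ether oxygen and bromide attacks the ethyl CH2 in an SN2 step, so only the O–ethyl bond breaks; the secondary benzoate should survive at or below 0 °C and keeps the carbinol carbon from being brominated.

Step 9
Reactants: 19 (S)-17-(3,5-dihydroxyphenyl)heptadecan-3-yl benzoate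
Product: 20 hansfordiol C, (S)-5-(15-hydroxyheptadecyl)benzene-1,3-diol
Conditions: NaOH (aq.), MeOH/THF, rt, Ar; then 1 M HCl to pH 5–6
Reagents that add atoms: none
Why: Ester saponification by acyl–oxygen cleavage, which does not touch the C–O bond of the stereocentre, so the S configuration should be retained; exclusion of air protects the electron-rich resorcinolate.

Compound list
1 | 1-hexadecyne | CCCCCCCCCCCCCCC#C | starting material
2 | N-methoxy-N-methylpropanamide | CCC(=O)N(C)OC | starting material
3 | lithium hexadec-1-yn-1-ide | CCCCCCCCCCCCCCC#C[Li] | intermediate (not isolated)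
4 | nonadec-4-yn-3-one | CCC(=O)C#CCCCCCCCCCCCCCC | intermediate
5 | (S)-nonadec-4-yn-3-ol | CC[C@H](O)C#CCCCCCCCCCCCCCC | intermediate
6 | dipotassium salt of 7 (alkoxide at C3, acetylide at C19) | CC[C@H]([O-])CCCCCCCCCCCCCCC#[C-].[K+].[K+] | intermediate (not isolated)
7 | (S)-nonadec-18-yn-3-ol | CC[C@H](O)CCCCCCCCCCCCCCC#C | intermediate
8 | benzoyl chloride | O=C(Cl)c1ccccc1 | starting material
9 | (S)-nonadec-18-yn-3-yl benzoate | CC[C@H](OC(=O)c1ccccc1)CCCCCCCCCCCCCCC#C | intermediate
10 | trichloroacetyl chloride | ClC(Cl)(Cl)C(Cl)=O | starting material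
11 | (S)-17-(4,4-dichloro-3-oxocyclobut-1-en-1-yl)heptadecan-3-yl benzoate | CC[C@H](OC(=O)c1ccccc1)CCCCCCCCCCCCCCC1=CC(=O)C1(Cl)Cl | intermediate
12 | (S)-17-(3-oxocyclobut-1-en-1-yl)heptadecan-3-yl benzoate | CC[C@H](OC(=O)c1ccccc1)CCCCCCCCCCCCCCC1=CC(=O)C1 | intermediate
13 | ethoxyacetylene | CCOC#C | starting material
14 | (S)-18-methylidene-20-oxoicos-19-en-3-yl benzoate (vinylketene) | CC[C@H](OC(=O)c1ccccc1)CCCCCCCCCCCCCCC(=C)C=C=O | intermediate (not isolated)
15 | (3S)-18-(2-ethoxy-4-oxocyclobut-2-en-1-yl)nonadec-18-en-3-yl benzoate (both epimers at the ring CH) | CC[C@H](OC(=O)c1ccccc1)CCCCCCCCCCCCCCC(=C)C1C(OCC)=CC1=O | intermediate (not isolated)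
16 | (3S,19E)-20-ethoxy-18-methylidene-22-oxodocosa-19,21-dien-3-yl benzoate (dienylketene) | CC[C@H](OC(=O)c1ccccc1)CCCCCCCCCCCCCCC(=C)/C=C(OCC)\C=C=O | intermediate (not isolated)
17 | (S)-17-(3-ethoxy-5-oxocyclohexa-1,3-dien-1-yl)heptadecan-3-yl benzoate | CC[C@H](OC(=O)c1ccccc1)CCCCCCCCCCCCCCC1=CC(OCC)=CC(=O)C1 | intermediate (not isolated)
18 | (S)-17-(3-ethoxy-5-hydroxyphenyl)heptadecan-3-yl benzoate | CC[C@H](OC(=O)c1ccccc1)CCCCCCCCCCCCCCc1cc(O)cc(OCC)c1 | intermediate
19 | (S)-17-(3,5-dihydroxyphenyl)heptadecan-3-yl benzoate | CC[C@H](OC(=O)c1ccccc1)CCCCCCCCCCCCCCc1cc(O)cc(O)c1 | intermediate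
20 | hansfordiol C, (S)-5-(15-hydroxyheptadecyl)benzene-1,3-diol | CC[C@H](O)CCCCCCCCCCCCCCc1cc(O)cc(O)c1 | target

Total step count: 9. Longest linear sequence: 9 steps, from 1-hexadecyne (1) to hansfordiol C (20).

Steps most likely to fail

Step 7. The vinylketene may be lost to oligomerisation or to O-acylation of the phenol as it forms, or the volatile ynol ether may decompose before the [2+2] step, so that the cascade stalls short of aromatisation. The fallback brings the aromatic ring in intact instead of building it. Setting out from 2, lithium tetradec-1-yn-1-ide (from commercial 1-tetradecyne, CCCCCCCCCCCCC#C, and n-BuLi) is acylated as in step 1 to heptadec-4-yn-3-one F1, which is reduced as in step 2 to (S)-heptadec-4-yn-3-ol F2 and isomerised as in step 3 to (S)-heptadec-16-yn-3-ol F3. Sonogashira coupling with commercial 1,3-bis(benzyloxy)-5-bromobenzene (PdCl2(PPh3)2, CuI, Et3N, 60 °C) should give (S)-17-[3,5-bis(benzyloxy)phenyl]heptadec-16-yn-3-ol F4. Hydrogenation (H2, Pd/C, EtOAc/MeOH) should then saturate the triple bond and cleave both benzyl ethers, coming back to the route at 20.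

Step 5. Dichloroketene may oligomerise faster than it adds to the unactivated alkyne, or the zinc salts may degrade the strained adduct, so that conversion stays low. The fallback replaces the ketene by a keteniminium ion. Setting out from 9, keteniminium–alkyne [2+2] cycloaddition (N,N-dimethylacetamide, Tf2O, 2,4,6-collidine, 1,2-dichloroethane, reflux) should give N-{3-[(15S)-15-(benzoyloxy)heptadecyl]cyclobut-2-en-1-ylidene}-N-methylmethanaminium triflate F5. Its hydrolysis with aqueous NaHCO3 comes back to the route at 12, and steps 5 and 6 are no longer needed.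

Step 3. The migration over fourteen positions may stall next to the secondary alkoxide and leave internal alkyne and allene isomers, or the strongly basic medium may erode the configuration of the carbinol carbon. The fallback separates the alkyne walk from the stereocentre. Setting out from 1, hydroxymethylation (n-BuLi, paraformaldehyde, THF) should give heptadec-2-yn-1-ol F6, and the same zipper conditions applied to this achiral primary propargylic alcohol should give heptadec-16-yn-1-ol F7. Oxidation (Dess–Martin periodinane, CH2Cl2) should give heptadec-16-ynal F8. Catalytic enantioselective ethyl transfer to the Si face of the aldehyde (Et2Zn, Ti(OiPr)4, (1R,2R)-1,2-bis(trifluoromethanesulfonamido)cyclohexane, PhMe, −20 °C) then comes back to the route at 7 and replaces steps 1 to 3.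

Further compounds
F1 | step 7 | heptadec-4-yn-3-one | CCC(=O)C#CCCCCCCCCCCCC
F2 | step 7 | (S)-heptadec-4-yn-3-ol | CC[C@H](O)C#CCCCCCCCCCCCC
F3 | step 7 | (S)-heptadec-16-yn-3-ol | CC[C@H](O)CCCCCCCCCCCCC#C
F4 | step 7 | (S)-17-[3,5-bis(benzyloxy)phenyl]heptadec-16-yn-3-ol | CC[C@H](O)CCCCCCCCCCCCC#Cc1cc(OCc2ccccc2)cc(OCc2ccccc2)c1
F5 | step 5 | N-{3-[(15S)-15-(benzoyloxy)heptadecyl]cyclobut-2-en-1-ylidene}-N-methylmethanaminium triflate | CC[C@H](OC(=O)c1ccccc1)CCCCCCCCCCCCCCC1=CC(=[N+](C)C)C1.[O-]S(=O)(=O)C(F)(F)F
F6 | step 3 | heptadec-2-yn-1-ol | OCC#CCCCCCCCCCCCCCC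
F7 | step 3 | heptadec-16-yn-1-ol | OCCCCCCCCCCCCCCCC#C
F8 | step 3 | heptadec-16-ynal | O=CCCCCCCCCCCCCCCC#C
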